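**Strategy.** The route rests on cutting two bonds at neighbouring carbons of ring A (the benzene ring; chroman numbering): O1–C8a, which closes ring B (the dihydropyran), and the bond from C8 to the prenyl CH2. The feature exploited is that C8a carries the tertiary ether oxygen O1 while C8, flanked by O1 and the C7 oxygen, carries the prenyl group. An aryne across C8–C8a can therefore take up the tethered C2 alkoxide at C8a and a prenyl electrophile at C8 in one flask. The precursor is an open-chain C8a-fluoroarene with the styryl group at C5, a methoxymethyl ether at O7 and a (3R)-3-silyloxy-2-methylbutan-2-ol chain on C4a.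

Key step: step 6

Remark on the chemistry: C3 of the target is (R); it is taken unchanged from commercial methyl (2R)-oxirane-2-carboxylate, and 3-fluoro-5-hydroxybenzaldehyde is assumed to be commercial.

Step 1
Reactants: 1 3-fluoro-5-hydroxybenzaldehyde
Product: 2 2-bromo-3-fluoro-5-hydroxybenzaldehyde
Conditions: Br2 (1.0 equiv), CH2Cl2, 0 °C to rt
Reagents that add atoms: bromine, BrBr
Why: Electrophilic aromatic bromination should occur para to the strongly activating hydroxyl, at the carbon between the formyl group and fluorine, as it does in 3-hydroxybenzaldehyde and 3-fluorophenol, while the formyl group tempers the ring against a second bromination.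

Step 2
Reactants: 2 2-bromo-3-fluoro-5-hydroxybenzaldehyde
Product: 3 2-bromo-3-fluoro-5-(methoxymethoxy)benzaldehyde
Conditions: MOMCl, iPr2NEt, CH2Cl2, 0 °C to rt
Reagents that add atoms: chloromethyl methyl ether, COCCl
Why: Base-mediated O-alkylation of the phenol with the α-chloro ether (Williamson-type acetal ether formation) is fast and leaves the aldehyde and both aryl halides untouched.

Step 3
Reactants: 3 2-bromo-3-fluoro-5-(methoxymethoxy)benzaldehyde; 4 diethyl benzylphosphonate
Product: 5 2-bromo-1-fluoro-5-(methoxymethoxy)-3-[(E)-2-phenylethenyl]benzene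
Conditions: KOtBu, THF, 0 °C to rt
Reagents that add atoms: none
Why: The Horner–Wadsworth–Emmons olefination of an aryl aldehyde with a benzylphosphonate anion should give the (E)-stilbene, the usual outcome for semi-stabilised phosphonate anions whose addition is reversible.

Step 4
Reactants: 5 2-bromo-1-fluoro-5-(methoxymethoxy)-3-[(E)-2-phenylethenyl]benzene; 6 methyl (2R)-oxirane-2-carboxylate
Product: 9 (3R)-4-[2-fluoro-4-(methoxymethoxy)-6-[(E)-2-phenylethenyl]phenyl]-2-methylbutane-2,3-diol, via arylmagnesium chloride 7 (not isolated), via hydroxy ester magnesium alkoxide 8 (not isolated)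
Conditions: iPrMgCl·LiCl (1.15 equiv), THF, 0 °C; CuI (10 mol %), 6 (1.3 equiv), −40 to −20 °C; then MeMgBr (4 equiv), −20 to 0 °C; aq. NH4Cl
Reagents that add atoms: methylmagnesium bromide, C[Mg]Br
Why: Bromine–magnesium exchange, helped by the ortho fluorine, gives an aryl Grignard reagent that under copper catalysis opens the glycidic ester in an SN2 sense at its CH2 carbon, and double Grignard addition of MeMgBr to the ester then builds the tertiary carbinol, so the (R) centre is simply C2 of the glycidate, whose C–O bond is never broken.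

Step 5
Reactants: 9 (3R)-4-[2-fluoro-4-(methoxymethoxy)-6-[(E)-2-phenylethenyl]phenyl]-2-methylbutane-2,3-diol
Product: 10 (3R)-4-[2-fluoro-4-(methoxymethoxy)-6-[(E)-2-phenylethenyl]phenyl]-2-methyl-3-[(triisopropylsilyl)oxy]butan-2-ol
Conditions: TIPSOTf (1.2 equiv), 2,6-lutidine, CH2Cl2, −40 to 0 °C
Reagents that add atoms: triisopropylsilyl trifluoromethanesulfonate, CC(C)[Si](OS(=O)(=O)C(F)(F)F)(C(C)C)C(C)C
Why: Silyl ether formation with the bulky silyl triflate should take place only at the secondary hydroxyl because the tertiary one is too hindered, and triisopropylsilyl is preferred to smaller silyl groups because it resists oxygen-to-oxygen silyl shift onto the neighbouring alkoxide in step 6.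

Step 6
Reactants: 10 (3R)-4-[2-fluoro-4-(methoxymethoxy)-6-[(E)-2-phenylethenyl]phenyl]-2-methyl-3-[(triisopropylsilyl)oxy]butan-2-ol; 11 1-bromo-3-methylbut-2-ene
Product: 16 (3R)-7-(methoxymethoxy)-2,2-dimethyl-8-(3-methylbut-2-en-1-yl)-5-[(E)-2-phenylethenyl]-3-[(triisopropylsilyl)oxy]-3,4-dihydro-2H-chromene, via C8-lithiated lithium alkoxide 12 (not isolated), via aryne lithium alkoxide 13 (not isolated), via 8-lithiochroman 14 (not isolated), via 8-chromanylcopper 15 (not isolated)
Conditions: n-BuLi (2.05 equiv), THF (0.02 M), −78 °C, 1 h; −78 to −20 °C; CuBr·SMe2 (1.2 equiv), −78 to −40 °C; 11 (3 equiv), −78 °C to rt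
Reagents that add atoms: none
Why: The first equivalent of n-BuLi should give the tertiary lithium alkoxide and the second should remove the C8 proton, the only ring hydrogen flanked by fluorine and the methoxymethyl ether; on warming this aryllithium loses LiF to give the C8–C8a aryne, the tethered alkoxide adds to C8a to form O1–C8a, and the C8 aryllithium so produced is moved to copper with CuBr·SMe2 and displaces bromide from the CH2 carbon of prenyl bromide to form C8–CH2. The closest known reaction types are the cyclisation of tethered alkoxides onto arynes to give chromans and dihydrobenzofurans, aryne cyclisation–electrophile trapping sequences started with organolithium bases, and the copper-mediated prenylation of aryllithiums that sit between two ether oxygens. Ring B closes in a 6-exo-dig mode, with the second aryne carbon (C8) left outside the new ring. No stereocentre is created, and C3 is not a reaction site, so its (R) configuration passes through unchanged. The step needs oxygen at C8a and carbon at C8, and only the tertiary oxygen may cyclise: the C2 alkoxide reaches C8a through a six-membered ring but C8 only through a seven-membered one, the inductive effect of O7 likewise sends the nucleophile to the remote aryne carbon so that charge builds at C8 beside oxygen, and the C3 oxygen is held as a triisopropylsilyl ether that should neither cyclise in a 5-exo mode nor shift to the alkoxide. An alkyllithium is chosen as base so that no N–H acid is present to protonate the C8 carbanion before copper and prenyl bromide arrive, and lithiation is run at −78 °C and high dilution to hold back addition of n-BuLi to the stilbene and capture of the aryne by a second molecule.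

Step 7
Reactants: 16 (3R)-7-(methoxymethoxy)-2,2-dimethyl-8-(3-methylbut-2-en-1-yl)-5-[(E)-2-phenylethenyl]-3-[(triisopropylsilyl)oxy]-3,4-dihydro-2H-chromene
Product: 17 (3R)-7-(methoxymethoxy)-2,2-dimethyl-8-(3-methylbut-2-en-1-yl)-5-[(E)-2-phenylethenyl]-3,4-dihydro-2H-chromen-3-ol
Conditions: Bu4NF (2 equiv), THF, rt to 45 °C
Reagents that add atoms: none
Why: Fluoride-mediated desilylation, driven by the strong Si–F bond, should free the C3 hydroxyl without touching the acetal, the alkenes or the stereocentre.

Step 8
Reactants: 17 (3R)-7-(methoxymethoxy)-2,2-dimethyl-8-(3-methylbut-2-en-1-yl)-5-[(E)-2-phenylethenyl]-3,4-dihydro-2H-chromen-3-ol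
Product: 18 (3R)-2,2-dimethyl-8-(3-methylbut-2-en-1-yl)-5-[(E)-2-phenylethenyl]-3,4-dihydro-2H-chromene-3,7-diol
Conditions: HCl (0.5 M in MeOH), rt
Reagents that add atoms: none
Why: Acid-catalysed acetal cleavage (transacetalisation to methanol) should remove the aryl methoxymethyl ether under conditions mild enough that the prenyl alkene next to the new phenol neither cyclises nor adds solvent.

**Compound list**

1 | 3-fluoro-5-hydroxybenzaldehyde | O=Cc1cc(O)cc(F)c1 | starting material
2 | 2-bromo-3-fluoro-5-hydroxybenzaldehyde | O=Cc1cc(O)cc(F)c1Br | intermediate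
3 | 2-bromo-3-fluoro-5-(methoxymethoxy)benzaldehyde | COCOc1cc(F)c(Br)c(C=O)c1 | intermediate
4 | diethyl benzylphosphonate | CCOP(=O)(Cc1ccccc1)OCC | starting material
5 | 2-bromo-1-fluoro-5-(methoxymethoxy)-3-[(E)-2-phenylethenyl]benzene | COCOc1cc(F)c(Br)c(/C=C/c2ccccc2)c1 | intermediate
6 | methyl (2R)-oxirane-2-carboxylate | COC(=O)[C@H]1CO1 | starting material
7 | [2-fluoro-4-(methoxymethoxy)-6-[(E)-2-phenylethenyl]phenyl]magnesium chloride, formed in the flask | COCOc1cc(F)c([Mg]Cl)c(/C=C/c2ccccc2)c1 | intermediate
8 | chloromagnesium alkoxide of methyl (2R)-3-[2-fluoro-4-(methoxymethoxy)-6-[(E)-2-phenylethenyl]phenyl]-2-hydroxypropanoate, formed in the flask | COCOc1cc(/C=C/c2ccccc2)c(C[C@@H](O[Mg]Cl)C(=O)OC)c(F)c1 | intermediate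
9 | (3R)-4-[2-fluoro-4-(methoxymethoxy)-6-[(E)-2-phenylethenyl]phenyl]-2-methylbutane-2,3-diol | COCOc1cc(/C=C/c2ccccc2)c(C[C@@H](O)C(C)(C)O)c(F)c1 | intermediate
10 | (3R)-4-[2-fluoro-4-(methoxymethoxy)-6-[(E)-2-phenylethenyl]phenyl]-2-methyl-3-[(triisopropylsilyl)oxy]butan-2-ol | COCOc1cc(/C=C/c2ccccc2)c(C[C@@H](O[Si](C(C)C)(C(C)C)C(C)C)C(C)(C)O)c(F)c1 | intermediate
11 | 1-bromo-3-methylbut-2-ene | CC(C)=CCBr | starting material
12 | lithium alkoxide of 10 lithiated at the ring carbon between fluorine and the methoxymethyl ether (C8), formed in the flask | COCOc1cc(/C=C/c2ccccc2)c(C[C@@H](O[Si](C(C)C)(C(C)C)C(C)C)C(C)(C)O[Li])c(F)c1[Li] | intermediate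
13 | C8–C8a aryne bearing the lithium alkoxide side chain, formed in the flask | COCOC1=CC(/C=C/c2ccccc2)=C(C[C@@H](O[Si](C(C)C)(C(C)C)C(C)C)C(C)(C)O[Li])C#C1 | intermediate
14 | (3R)-8-lithio-7-(methoxymethoxy)-2,2-dimethyl-5-[(E)-2-phenylethenyl]-3-[(triisopropylsilyl)oxy]-3,4-dihydro-2H-chromene, formed in the flask | [Li]c1c(OCOC)cc(/C=C/c2ccccc2)c2c1OC(C)(C)[C@H](O[Si](C(C)C)(C(C)C)C(C)C)C2 | intermediate
15 | the corresponding 8-chromanylcopper species, formed in the flask | [Cu]c1c(OCOC)cc(/C=C/c2ccccc2)c2c1OC(C)(C)[C@H](O[Si](C(C)C)(C(C)C)C(C)C)C2 | intermediate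
16 | (3R)-7-(methoxymethoxy)-2,2-dimethyl-8-(3-methylbut-2-en-1-yl)-5-[(E)-2-phenylethenyl]-3-[(triisopropylsilyl)oxy]-3,4-dihydro-2H-chromene | CC(C)=CCc1c(OCOC)cc(/C=C/c2ccccc2)c2c1OC(C)(C)[C@H](O[Si](C(C)C)(C(C)C)C(C)C)C2 | intermediate
17 | (3R)-7-(methoxymethoxy)-2,2-dimethyl-8-(3-methylbut-2-en-1-yl)-5-[(E)-2-phenylethenyl]-3,4-dihydro-2H-chromen-3-ol | CC(C)=CCc1c(OCOC)cc(/C=C/c2ccccc2)c2c1OC(C)(C)[C@H](O)C2 | intermediate
18 | (3R)-2,2-dimethyl-8-(3-methylbut-2-en-1-yl)-5-[(E)-2-phenylethenyl]-3,4-dihydro-2H-chromene-3,7-diol | CC(C)=CCc1c(O)cc(/C=C/c2ccccc2)c2c1OC(C)(C)[C@H](O)C2 | target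

**Total step count:** 8
**Longest linear sequence:** 8 steps (1 to 18)

**Steps most likely to fail**

1. Step 6. What may go wrong: protonation of the C8 carbanion before it is captured; capture of the aryne by a second molecule (aryllithium or residual butyllithium) in place of the internal alkoxide; addition of butyllithium across the stilbene; allylic transposition during prenyl transfer. Fallback: the two bond formations are separated. Setting out from 10, LiN(iPr)2 (3 equiv, THF, −78 to 0 °C) generates the aryne and the alkoxide closes ring B, the diisopropylamine formed protonating C8 to give (3R)-7-(methoxymethoxy)-2,2-dimethyl-5-[(E)-2-phenylethenyl]-3-[(triisopropylsilyl)oxy]-3,4-dihydro-2H-chromene F1. Directed ortho-lithiation of F1 at C8, between the two ether oxygens (sec-BuLi, TMEDA, THF, −78 °C, where addition to the stilbene is slow), followed by CuBr·SMe2 and prenyl bromide 11, comes back to the route at 16.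

2. Step 4. What may go wrong: sluggish bromine–magnesium exchange; loss of fluoride from the ortho-fluoro Grignard reagent; attack of the aryl Grignard reagent on the ester carbonyl before the epoxide opens. Fallback: the side chain is attached by palladium-catalysed ketone α-arylation and C3 is set by reagent-controlled reduction. Commercial 3-hydroxy-3-methylbutan-2-one is silylated (Et3SiCl, imidazole, DMF) to 3-methyl-3-[(triethylsilyl)oxy]butan-2-one F2. Setting out from 5, Pd2(dba)3, XPhos (2-dicyclohexylphosphino-2′,4′,6′-triisopropylbiphenyl) and NaOtBu in toluene at 70 °C arylate the only enolisable carbon of the ketone to give 1-[2-fluoro-4-(methoxymethoxy)-6-[(E)-2-phenylethenyl]phenyl]-3-methyl-3-[(triethylsilyl)oxy]butan-2-one F3. Corey–Bakshi–Shibata reduction with (S)-1-methyl-3,3-diphenyltetrahydro-1H,3H-pyrrolo[1,2-c][1,3,2]oxazaborole and catecholborane in toluene at −78 °C, with the quaternary silyloxy carbon as the large group, should give (2R)-1-[2-fluoro-4-(methoxymethoxy)-6-[(E)-2-phenylethenyl]phenyl]-3-methyl-3-[(triethylsilyl)oxy]butan-2-ol F4. Bu4NF in THF then removes the triethylsilyl group and the route is rejoined at 9.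

3. Step 1. What may go wrong: bromination at a position ortho to the hydroxyl instead of para, or twofold bromination. Fallback: the bromine is placed by directed ortho-metalation instead of electrophilic substitution. Setting out from 1, iPr3SiCl and imidazole in DMF give 3-fluoro-5-[(triisopropylsilyl)oxy]benzaldehyde F5. LiN(Me)CH2CH2NMe2 in THF at −20 °C adds to the formyl group to give the lithium α-amino alkoxide of F5, F6. sec-BuLi at −78 °C lithiates the one carbon flanked by this directing group and fluorine, the bulky silyl ether shielding both of its own ortho positions, to give the C2-lithiated α-amino alkoxide F7. BrCl2C–CCl2Br followed by aqueous acid then gives 2-bromo-3-fluoro-5-[(triisopropylsilyl)oxy]benzaldehyde F8, and Bu4NF in THF returns the route to 2.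

**Further compounds**

F1 | step 6 | (3R)-7-(methoxymethoxy)-2,2-dimethyl-5-[(E)-2-phenylethenyl]-3-[(triisopropylsilyl)oxy]-3,4-dihydro-2H-chromene | COCOc1cc(/C=C/c2ccccc2)c2c(c1)OC(C)(C)[C@H](O[Si](C(C)C)(C(C)C)C(C)C)C2
F2 | step 4 | 3-methyl-3-[(triethylsilyl)oxy]butan-2-one | CC(=O)C(C)(C)O[Si](CC)(CC)CC
F3 | step 4 | 1-[2-fluoro-4-(methoxymethoxy)-6-[(E)-2-phenylethenyl]phenyl]-3-methyl-3-[(triethylsilyl)oxy]butan-2-one | COCOc1cc(/C=C/c2ccccc2)c(CC(=O)C(C)(C)O[Si](CC)(CC)CC)c(F)c1
F4 | step 4 | (2R)-1-[2-fluoro-4-(methoxymethoxy)-6-[(E)-2-phenylethenyl]phenyl]-3-methyl-3-[(triethylsilyl)oxy]butan-2-ol | COCOc1cc(/C=C/c2ccccc2)c(C[C@@H](O)C(C)(C)O[Si](CC)(CC)CC)c(F)c1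
F5 | step 1 | 3-fluoro-5-[(triisopropylsilyl)oxy]benzaldehyde | O=Cc1cc(F)cc(O[Si](C(C)C)(C(C)C)C(C)C)c1
F6 | step 1 | lithium α-amino alkoxide of F5 (adduct with LiN(Me)CH2CH2NMe2) | CN(C)CCN(C)C(O[Li])c1cc(F)cc(O[Si](C(C)C)(C(C)C)C(C)C)c1
F7 | step 1 | C2-lithiated α-amino alkoxide | CN(C)CCN(C)C(O[Li])c1cc(O[Si](C(C)C)(C(C)C)C(C)C)cc(F)c1[Li]
F8 | step 1 | 2-bromo-3-fluoro-5-[(triisopropylsilyl)oxy]benzaldehyde | O=Cc1cc(O[Si](C(C)C)(C(C)C)C(C)C)cc(F)c1Br
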